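The route rests on cutting ring B, the central phloroglucinol ring (C1 and C5 bear the outer aryl rings, C2, C4 and C6 the hydroxyls, C3 a hydrogen), into a 2-aryl-3-siloxycyclobutenone and an aryl siloxyalkyne that carry the same protected phloroglucinol ring. A Danheiser benzannulation joins them in one thermal operation: it forms C1–C2 and C5–C6, closes ring B and delivers its alternating oxygens from one ketene carbonyl (C2) and two silyl ynol ether carbons (C4, C6), so neither tetra-ortho-substituted biaryl bond has to be made by coupling. Each outer ring enters with two benzyl ethers and one methoxymethyl ether, which marks the oxygen that later becomes the sulfate.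

Key step: step 5

Assumption 1: the target SMILES gives no configuration for the two biaryl axes, so the route is not atroposelective and any separable rotamers are carried on as a mixture.
Assumption 2: aryl sulfates are drawn and counted as hydrogen sulfates; in practice 22 and 23 would be handled as pyridinium or tetrabutylammonium salts and the acid form of 24 released at the very end.

Step 1
Reactants: 1 methyl 2,4,6-trihydroxybenzoate; 2 benzyl bromide
Product: 3 methyl 2,4-bis(benzyloxy)-6-hydroxybenzoate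
Conditions: BnBr (2.05 equiv), K2CO3, DMF, rt
Reagents that add atoms: benzyl bromide (2), BrCc1ccccc1
Why: Williamson ether synthesis in which the para hydroxyl and one ortho hydroxyl are alkylated, while the last ortho hydroxyl, hydrogen-bonded to the ester carbonyl, is the least nucleophilic and should stay free.

Step 2
Reactants: 3 methyl 2,4-bis(benzyloxy)-6-hydroxybenzoate; 4 chloromethyl methyl ether
Product: 5 methyl 2,4-bis(benzyloxy)-6-(methoxymethoxy)benzoate
Conditions: NaH, MOMCl, DMF, 0 °C to rt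
Reagents that add atoms: chloromethyl methyl ether (4), COCCl
Why: Williamson-type O-alkylation in which NaH breaks the chelate and the phenoxide is trapped by the reactive α-chloro ether, giving the acetal that marks the future sulfate oxygen.

Step 3
Reactants: 5 methyl 2,4-bis(benzyloxy)-6-(methoxymethoxy)benzoate; 6 dibromomethane; 7 triisopropylsilyl trifluoromethanesulfonate
Product: 10 {[2,4-bis(benzyloxy)-6-(methoxymethoxy)phenyl]ethynyloxy}triisopropylsilane, via lithium dibromoenolate 8 (not isolated), via lithium ynolate 9 (not isolated)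
Conditions: CH2Br2, lithium 2,2,6,6-tetramethylpiperidide, THF, −78 °C; then 5; LiN(SiMe3)2, −78 to −20 °C; n-BuLi, −78 to 0 °C; TIPSOTf, −78 to 0 °C
Reagents that add atoms: dibromomethane (6), BrCBr; triisopropylsilyl trifluoromethanesulfonate (7), CC(C)[Si](OS(=O)(=O)C(F)(F)F)(C(C)C)C(C)C
Why: Kowalski ynolate formation, in which dibromomethyllithium adds to the ester, enolate 8 undergoes bromine–lithium exchange and a Fritsch–Buttenberg–Wiechell-type 1,2-shift of the electron-rich aryl group to ynolate 9, and the bulky silyl triflate silylates oxygen instead of carbon.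

Step 4
Reactants: 10 {[2,4-bis(benzyloxy)-6-(methoxymethoxy)phenyl]ethynyloxy}triisopropylsilane (a little under half of the material); 11 diketene
Product: 13 2-[2,4-bis(benzyloxy)-6-(methoxymethoxy)phenyl]-3-(triisopropylsilyloxy)cyclobut-2-en-1-one, via ketene 12 (not isolated)
Conditions: 11 cracked at 550 °C in a N2 stream, ketene passed into 10 in CH2Cl2, 0 °C to rt
Reagents that add atoms: ketene (12, made from diketene 11), C=C=O
Why: [2+2] cycloaddition of ketene with a silyl ynol ether, in which the nucleophilic aryl-bearing alkyne carbon attacks the ketene carbonyl carbon and so fixes the 2-aryl-3-siloxy pattern, while the bulky triisopropylsilyl group protects the vinylogous silyl ester from hydrolysis.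

Step 5
Reactants: 13 2-[2,4-bis(benzyloxy)-6-(methoxymethoxy)phenyl]-3-(triisopropylsilyloxy)cyclobut-2-en-1-one; 10 {[2,4-bis(benzyloxy)-6-(methoxymethoxy)phenyl]ethynyloxy}triisopropylsilane
Product: 18 2,4-bis[2,4-bis(benzyloxy)-6-(methoxymethoxy)phenyl]-3,5-bis(triisopropylsilyloxy)phenol, via vinylketene 14 (not isolated), via vinylcyclobutenone 15 (not isolated), via dienylketene 16 (not isolated), via cyclohexadienone 17 (not isolated)
Conditions: 10 (1.2 equiv), toluene (0.3 M), 80 to 110 °C, sealed tube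
Reagents that add atoms: none
Why: On heating, 13 opens by 4π electrocyclic cleavage of its C(=O)–CH2 bond to vinylketene 14, the ynol ether 10 adds across the ketene C=C in a [2+2] cycloaddition to give vinylcyclobutenone 15, a second 4π opening gives dienylketene 16, and 6π electrocyclisation to dienone 17 followed by tautomerisation gives phenol 18. The closest known reaction is the Danheiser benzannulation of cyclobutenones with trialkylsiloxyalkynes, which gives resorcinol monosilyl ethers. Ring B is the only ring closed, and it closes by the thermal disrotatory 6π electrocyclisation of 16, in which the ketene carbon (C2) bonds to the CH2 terminus (C3). No stereocentre is formed, since the quaternary carbon of 15 is lost again on ring opening, and the two biaryl axes are not controlled. The one selectivity required is the regiochemistry of the [2+2] step, and the polarisation of 10 secures it: the aryl-bearing alkyne carbon is the nucleophilic terminus and attacks the ketene carbonyl carbon (C1–C2), so the siloxy-bearing carbon has to join the ketene α-carbon (C6–C5) and the three oxygens fall on C2, C4 and C6. Both crowded aryl–ring B bonds are already in place as aryl–alkyne and aryl–alkene bonds, so the steric demand is moved from a biaryl coupling to a cycloaddition.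

Step 6
Reactants: 18 2,4-bis[2,4-bis(benzyloxy)-6-(methoxymethoxy)phenyl]-3,5-bis(triisopropylsilyloxy)phenol; 2 benzyl bromide
Product: 19 1-(benzyloxy)-2,4-bis[2,4-bis(benzyloxy)-6-(methoxymethoxy)phenyl]-3,5-bis(triisopropylsilyloxy)benzene
Conditions: BnBr, K2CO3, Bu4NI (cat.), acetone, reflux
Reagents that add atoms: benzyl bromide (2), BrCc1ccccc1
Why: Williamson ether synthesis on the only free hydroxyl, under a weak base in acetone that should leave the aryl silyl ethers alone, so that C2–OH of ring B cannot be sulfated later and O-alkylation is not in competition with C-alkylation of a free phloroglucinol.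

Step 7
Reactants: 19 1-(benzyloxy)-2,4-bis[2,4-bis(benzyloxy)-6-(methoxymethoxy)phenyl]-3,5-bis(triisopropylsilyloxy)benzene
Product: 20 2,2'-[4-(benzyloxy)-2,6-bis(triisopropylsilyloxy)-1,3-phenylene]bis[3,5-bis(benzyloxy)phenol]
Conditions: HCl (2 M), MeOH/THF, 40 °C
Reagents that add atoms: none
Why: Acid-catalysed acetal cleavage (transacetalisation to dimethoxymethane), to which aryl methoxymethyl ethers respond under mild conditions whereas aryl benzyl and aryl triisopropylsilyl ethers should be stable.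

Step 8
Reactants: 20 2,2'-[4-(benzyloxy)-2,6-bis(triisopropylsilyloxy)-1,3-phenylene]bis[3,5-bis(benzyloxy)phenol]; 21 sulfur trioxide–pyridine complex
Product: 22 [4-(benzyloxy)-2,6-bis(triisopropylsilyloxy)-1,3-phenylene]bis[3,5-bis(benzyloxy)-2,1-phenylene] bis(hydrogen sulfate)
Conditions: SO3·pyridine (6 equiv), pyridine, 50 °C
Reagents that add atoms: sulfur trioxide–pyridine complex (21), O=S(=O)([O-])[n+]1ccccc1
Why: O-sulfation of phenols with an amine–sulfur trioxide complex, in which the two hydroxyls freed in step 7 are the only ones available, so the protecting-group pattern fixes the sulfate positions.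

Step 9
Reactants: 22 [4-(benzyloxy)-2,6-bis(triisopropylsilyloxy)-1,3-phenylene]bis[3,5-bis(benzyloxy)-2,1-phenylene] bis(hydrogen sulfate)
Product: 23 [4-(benzyloxy)-2,6-dihydroxy-1,3-phenylene]bis[3,5-bis(benzyloxy)-2,1-phenylene] bis(hydrogen sulfate)
Conditions: Bu4NF, AcOH, THF, 0 °C to rt
Reagents that add atoms: none
Why: Fluoride-induced desilylation driven by Si–F bond formation, to which aryl sulfate monoesters and benzyl ethers are inert when the fluoride is buffered.

Step 10
Reactants: 23 [4-(benzyloxy)-2,6-dihydroxy-1,3-phenylene]bis[3,5-bis(benzyloxy)-2,1-phenylene] bis(hydrogen sulfate)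
Product: 24 (2,4,6-trihydroxy-1,3-phenylene)bis(3,5-dihydroxy-2,1-phenylene) bis(hydrogen sulfate), CNP0320583.0
Conditions: H2 (1 atm), Pd/C, MeOH/THF, rt; then cation-exchange resin (H+ form), 0 °C, under argon
Reagents that add atoms: none
Why: Catalytic hydrogenolysis of the five benzyl aryl ethers over Pd/C, which should not touch aryl sulfate monoesters under neutral conditions, followed by a cold pass through acid-form resin to give the hydrogen sulfate form.

Compound list
1 | methyl 2,4,6-trihydroxybenzoate | COC(=O)c1c(O)cc(O)cc1O | starting material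
2 | benzyl bromide | BrCc1ccccc1 | starting material
3 | methyl 2,4-bis(benzyloxy)-6-hydroxybenzoate | COC(=O)c1c(O)cc(OCc2ccccc2)cc1OCc1ccccc1 | intermediate
4 | chloromethyl methyl ether | COCCl | starting material
5 | methyl 2,4-bis(benzyloxy)-6-(methoxymethoxy)benzoate | COC(=O)c1c(OCOC)cc(OCc2ccccc2)cc1OCc1ccccc1 | intermediate
6 | dibromomethane | BrCBr | starting material
7 | triisopropylsilyl trifluoromethanesulfonate | CC(C)[Si](OS(=O)(=O)C(F)(F)F)(C(C)C)C(C)C | starting material
8 | lithium 1-[2,4-bis(benzyloxy)-6-(methoxymethoxy)phenyl]-2,2-dibromoethen-1-olate (not isolated) | [Li]OC(=C(Br)Br)c1c(OCOC)cc(OCc2ccccc2)cc1OCc1ccccc1 | intermediate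
9 | lithium 2-[2,4-bis(benzyloxy)-6-(methoxymethoxy)phenyl]ethyn-1-olate (not isolated) | [Li]OC#Cc1c(OCOC)cc(OCc2ccccc2)cc1OCc1ccccc1 | intermediate
10 | {[2,4-bis(benzyloxy)-6-(methoxymethoxy)phenyl]ethynyloxy}triisopropylsilane | CC(C)[Si](C(C)C)(C(C)C)OC#Cc1c(OCOC)cc(OCc2ccccc2)cc1OCc1ccccc1 | intermediate
11 | diketene (4-methylideneoxetan-2-one) | C=C1CC(=O)O1 | starting material
12 | ketene (ethenone; not isolated) | C=C=O | intermediate
13 | 2-[2,4-bis(benzyloxy)-6-(methoxymethoxy)phenyl]-3-(triisopropylsilyloxy)cyclobut-2-en-1-one | O=C1CC(O[Si](C(C)C)(C(C)C)C(C)C)=C1c1c(OCOC)cc(OCc2ccccc2)cc1OCc1ccccc1 | intermediate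
14 | 2-[2,4-bis(benzyloxy)-6-(methoxymethoxy)phenyl]-3-(triisopropylsilyloxy)buta-1,3-dien-1-one (not isolated) | O=C=C(C(=C)O[Si](C(C)C)(C(C)C)C(C)C)c1c(OCOC)cc(OCc2ccccc2)cc1OCc1ccccc1 | intermediate
15 | 2,4-bis[2,4-bis(benzyloxy)-6-(methoxymethoxy)phenyl]-3-(triisopropylsilyloxy)-4-[1-(triisopropylsilyloxy)ethenyl]cyclobut-2-en-1-one (racemic; not isolated) | O=C1C(c2c(OCOC)cc(OCc3ccccc3)cc2OCc2ccccc2)=C(O[Si](C(C)C)(C(C)C)C(C)C)C1(C(=C)O[Si](C(C)C)(C(C)C)C(C)C)c1c(OCOC)cc(OCc2ccccc2)cc1OCc1ccccc1 | intermediate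
16 | (3E)-2,4-bis[2,4-bis(benzyloxy)-6-(methoxymethoxy)phenyl]-3,5-bis(triisopropylsilyloxy)hexa-1,3,5-trien-1-one (C2 and C5 cis across C3=C4; not isolated) | O=C=C(c1c(OCOC)cc(OCc2ccccc2)cc1OCc1ccccc1)/C(O[Si](C(C)C)(C(C)C)C(C)C)=C(/c1c(OCOC)cc(OCc2ccccc2)cc1OCc1ccccc1)C(=C)O[Si](C(C)C)(C(C)C)C(C)C | intermediate
17 | 2,4-bis[2,4-bis(benzyloxy)-6-(methoxymethoxy)phenyl]-3,5-bis(triisopropylsilyloxy)cyclohexa-2,4-dien-1-one (not isolated) | O=C1CC(O[Si](C(C)C)(C(C)C)C(C)C)=C(c2c(OCOC)cc(OCc3ccccc3)cc2OCc2ccccc2)C(O[Si](C(C)C)(C(C)C)C(C)C)=C1c1c(OCOC)cc(OCc2ccccc2)cc1OCc1ccccc1 | intermediate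
18 | 2,4-bis[2,4-bis(benzyloxy)-6-(methoxymethoxy)phenyl]-3,5-bis(triisopropylsilyloxy)phenol | Oc1cc(O[Si](C(C)C)(C(C)C)C(C)C)c(-c2c(OCOC)cc(OCc3ccccc3)cc2OCc2ccccc2)c(O[Si](C(C)C)(C(C)C)C(C)C)c1-c1c(OCOC)cc(OCc2ccccc2)cc1OCc1ccccc1 | intermediate
19 | 1-(benzyloxy)-2,4-bis[2,4-bis(benzyloxy)-6-(methoxymethoxy)phenyl]-3,5-bis(triisopropylsilyloxy)benzene | c1ccccc1COc1cc(O[Si](C(C)C)(C(C)C)C(C)C)c(-c2c(OCOC)cc(OCc3ccccc3)cc2OCc2ccccc2)c(O[Si](C(C)C)(C(C)C)C(C)C)c1-c1c(OCOC)cc(OCc2ccccc2)cc1OCc1ccccc1 | intermediate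
20 | 2,2'-[4-(benzyloxy)-2,6-bis(triisopropylsilyloxy)-1,3-phenylene]bis[3,5-bis(benzyloxy)phenol] | c1ccccc1COc1cc(O[Si](C(C)C)(C(C)C)C(C)C)c(-c2c(O)cc(OCc3ccccc3)cc2OCc2ccccc2)c(O[Si](C(C)C)(C(C)C)C(C)C)c1-c1c(O)cc(OCc2ccccc2)cc1OCc1ccccc1 | intermediate
21 | sulfur trioxide–pyridine complex | O=S(=O)([O-])[n+]1ccccc1 | starting material
22 | [4-(benzyloxy)-2,6-bis(triisopropylsilyloxy)-1,3-phenylene]bis[3,5-bis(benzyloxy)-2,1-phenylene] bis(hydrogen sulfate) | c1ccccc1COc1cc(O[Si](C(C)C)(C(C)C)C(C)C)c(-c2c(OS(=O)(=O)O)cc(OCc3ccccc3)cc2OCc2ccccc2)c(O[Si](C(C)C)(C(C)C)C(C)C)c1-c1c(OS(=O)(=O)O)cc(OCc2ccccc2)cc1OCc1ccccc1 | intermediate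
23 | [4-(benzyloxy)-2,6-dihydroxy-1,3-phenylene]bis[3,5-bis(benzyloxy)-2,1-phenylene] bis(hydrogen sulfate) | c1ccccc1COc1cc(O)c(-c2c(OS(=O)(=O)O)cc(OCc3ccccc3)cc2OCc2ccccc2)c(O)c1-c1c(OS(=O)(=O)O)cc(OCc2ccccc2)cc1OCc1ccccc1 | intermediate
24 | (2,4,6-trihydroxy-1,3-phenylene)bis(3,5-dihydroxy-2,1-phenylene) bis(hydrogen sulfate), CNP0320583.0 | O=S(=O)(O)Oc1cc(O)cc(O)c1-c1c(O)cc(O)c(-c2c(O)cc(O)cc2OS(=O)(=O)O)c1O | target

Total step count: 10
Longest linear sequence: 10 steps (1 to 24; alkyne 10 enters twice, in steps 4 and 5)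

Steps most likely to fail

Step 5. The bimolecular [2+2] between the fully substituted ketene carbon of 14 and the hindered alkyne 10 may be outrun by reclosure or dimerisation of the vinylketene, or by attack of an ortho ether oxygen on the ketene. The fallback gives up the annulation and makes both biaryl bonds by cross-coupling. It sets out from ester 5 and comes back to the route at target 24.
- Saponification (KOH, aqueous DMSO, 80 °C, careful acidification at 0 °C) should give 2,4-bis(benzyloxy)-6-(methoxymethoxy)benzoic acid F1.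
- Decarboxylative ipso-iodination (I2, K3PO4, MeCN, 100 °C) should give 1,5-bis(benzyloxy)-2-iodo-3-(methoxymethoxy)benzene F2.
- Iodine–lithium exchange (n-BuLi, THF, −78 °C) gives [2,4-bis(benzyloxy)-6-(methoxymethoxy)phenyl]lithium F3, and ZnCl2 converts it into [2,4-bis(benzyloxy)-6-(methoxymethoxy)phenyl]zinc chloride F4.
- Commercial 1,3,5-tris(benzyloxy)benzene is dibrominated (NBS, 2 equiv, MeCN, 0 °C) to 1,3,5-tris(benzyloxy)-2,4-dibromobenzene F5.
- Twofold Negishi coupling of F5 with F4 (Pd2(dba)3, RuPhos, THF/NMP, 70 °C) would give 1,3,5-tris(benzyloxy)-2,4-bis[2,4-bis(benzyloxy)-6-(methoxymethoxy)phenyl]benzene F6.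
- Acetal cleavage as in step 7 gives 2,2'-[2,4,6-tris(benzyloxy)-1,3-phenylene]bis[3,5-bis(benzyloxy)phenol] F7.
- Sulfation as in step 8 gives [2,4,6-tris(benzyloxy)-1,3-phenylene]bis[3,5-bis(benzyloxy)-2,1-phenylene] bis(hydrogen sulfate) F8, and hydrogenolysis as in step 10 gives 24.

Step 3. Dibromomethyllithium may decompose before it adds to the di-ortho-substituted, electron-rich ester, and excess butyllithium may metalate ring or benzylic positions on warming. The fallback reaches the ynolate by oxidation of an acetylide. It sets out from ester 5 and comes back to the route at siloxyalkyne 10.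
- LiAlH4 (THF, 0 °C) reduces 5 to [2,4-bis(benzyloxy)-6-(methoxymethoxy)phenyl]methanol F9, and MnO2 (CH2Cl2, rt) oxidises this to 2,4-bis(benzyloxy)-6-(methoxymethoxy)benzaldehyde F10.
- Ohira–Bestmann homologation (dimethyl (1-diazo-2-oxopropyl)phosphonate, K2CO3, MeOH) gives 1,5-bis(benzyloxy)-2-ethynyl-3-(methoxymethoxy)benzene F11.
- LiN(SiMe3)2 (THF, −78 °C) gives lithium [2,4-bis(benzyloxy)-6-(methoxymethoxy)phenyl]acetylide F12.
- Oxidation with lithium tert-butyl peroxide F13 (from t-BuOOH and LiN(SiMe3)2, −78 to 0 °C) gives ynolate 9, which TIPSOTf silylates to 10.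

Step 4. Ketene may polymerise faster than it adds to the hindered alkyne, and the siloxycyclobutenone may be hydrolysed to the 1,3-dione during isolation. The fallback uses a more electrophilic ketene and removes its halogens afterwards. It sets out from siloxyalkyne 10 and comes back to the route at cyclobutenone 13.
- Dichloroketene F14, made in the flask from Cl3CCOCl and Zn(Cu) in Et2O at rt, should add to 10 with the same regiochemistry to give 2-[2,4-bis(benzyloxy)-6-(methoxymethoxy)phenyl]-4,4-dichloro-3-(triisopropylsilyloxy)cyclobut-2-en-1-one F15.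
- Buffered zinc reduction (Zn, AcOH, TMEDA, EtOH, 0 °C) removes both chlorines and gives 13.

Further compounds
F1 | step 5 | 2,4-bis(benzyloxy)-6-(methoxymethoxy)benzoic acid | OC(=O)c1c(OCOC)cc(OCc2ccccc2)cc1OCc1ccccc1
F2 | step 5 | 1,5-bis(benzyloxy)-2-iodo-3-(methoxymethoxy)benzene | Ic1c(OCOC)cc(OCc2ccccc2)cc1OCc1ccccc1
F3 | step 5 | [2,4-bis(benzyloxy)-6-(methoxymethoxy)phenyl]lithium | [Li]c1c(OCOC)cc(OCc2ccccc2)cc1OCc1ccccc1
F4 | step 5 | [2,4-bis(benzyloxy)-6-(methoxymethoxy)phenyl]zinc chloride | Cl[Zn]c1c(OCOC)cc(OCc2ccccc2)cc1OCc1ccccc1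
F5 | step 5 | 1,3,5-tris(benzyloxy)-2,4-dibromobenzene | Brc1c(OCc2ccccc2)cc(OCc2ccccc2)c(Br)c1OCc1ccccc1
F6 | step 5 | 1,3,5-tris(benzyloxy)-2,4-bis[2,4-bis(benzyloxy)-6-(methoxymethoxy)phenyl]benzene | c1ccccc1COc1cc(OCc2ccccc2)c(-c2c(OCOC)cc(OCc3ccccc3)cc2OCc2ccccc2)c(OCc2ccccc2)c1-c1c(OCOC)cc(OCc2ccccc2)cc1OCc1ccccc1
F7 | step 5 | 2,2'-[2,4,6-tris(benzyloxy)-1,3-phenylene]bis[3,5-bis(benzyloxy)phenol] | c1ccccc1COc1cc(OCc2ccccc2)c(-c2c(O)cc(OCc3ccccc3)cc2OCc2ccccc2)c(OCc2ccccc2)c1-c1c(O)cc(OCc2ccccc2)cc1OCc1ccccc1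
F8 | step 5 | [2,4,6-tris(benzyloxy)-1,3-phenylene]bis[3,5-bis(benzyloxy)-2,1-phenylene] bis(hydrogen sulfate) | c1ccccc1COc1cc(OCc2ccccc2)c(-c2c(OS(=O)(=O)O)cc(OCc3ccccc3)cc2OCc2ccccc2)c(OCc2ccccc2)c1-c1c(OS(=O)(=O)O)cc(OCc2ccccc2)cc1OCc1ccccc1
F9 | step 3 | [2,4-bis(benzyloxy)-6-(methoxymethoxy)phenyl]methanol | OCc1c(OCOC)cc(OCc2ccccc2)cc1OCc1ccccc1
F10 | step 3 | 2,4-bis(benzyloxy)-6-(methoxymethoxy)benzaldehyde | O=Cc1c(OCOC)cc(OCc2ccccc2)cc1OCc1ccccc1
F11 | step 3 | 1,5-bis(benzyloxy)-2-ethynyl-3-(methoxymethoxy)benzene | C#Cc1c(OCOC)cc(OCc2ccccc2)cc1OCc1ccccc1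
F12 | step 3 | lithium [2,4-bis(benzyloxy)-6-(methoxymethoxy)phenyl]acetylide | [Li]C#Cc1c(OCOC)cc(OCc2ccccc2)cc1OCc1ccccc1
F13 | step 3 | lithium tert-butyl peroxide | [Li]OOC(C)(C)C
F14 | step 4 | dichloroketene | O=C=C(Cl)Cl
F15 | step 4 | 2-[2,4-bis(benzyloxy)-6-(methoxymethoxy)phenyl]-4,4-dichloro-3-(triisopropylsilyloxy)cyclobut-2-en-1-one | O=C1C(Cl)(Cl)C(O[Si](C(C)C)(C(C)C)C(C)C)=C1c1c(OCOC)cc(OCc2ccccc2)cc1OCc1ccccc1
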